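Ring B (C4a–C5–C6–C7–C8–C8a, isochromene numbering) is cut at C4a–C5 and C6–C7. Its C8 ketone, the aldol carbinol C6 and the enone β-carbon C4a form a consonant pattern, so C7–C8–C8a–C4a is used as a 1,4-zwitterion and C5–C6 as an acetaldehyde silyl enol ether. The zwitterion is stored in a 3-ethoxycyclobutanone, made by ketene–enol ether [2+2] cycloaddition from a ketene that already carries the aryl ester. EtAlCl2 opens the four-membered ring and the enol ether closes ring B in one operation, setting C6 and C7 trans. Acid then forms the enone and pyran ring A; the racemate is resolved at the end.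

Key step: step 9

Remark: the route sets only the relative (trans) configuration at C6/C7; the absolute configuration comes from the resolution in step 12. Compounds 16 and 18–21 are racemic and are drawn as the enantiomer that leads to the target; racemate 22 is written as both enantiomers.
Remark: 7 and 16 are used as isomer mixtures, because the centres concerned (C4a, C8a and the lactate carbon) lose their configuration in steps 8–10.

Step 1
Reactants: 1 (E)-1-bromoprop-1-ene; 2 3,3-diethoxyprop-1-yne
Product: 3 (2E)-6,6-diethoxyhex-2-en-4-yne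
Conditions: Pd(PPh3)2Cl2 (2 mol %), CuI (4 mol %), Et3N, THF, rt
Reagents that add atoms: none
Why: Sonogashira coupling of the vinyl bromide with the terminal alkyne should retain the (E)-geometry and leave the acetal untouched under the basic conditions.

Step 2
Reactants: 3 (2E)-6,6-diethoxyhex-2-en-4-yne
Product: 4 [(4E)-1-ethoxyhex-4-en-2-yn-1-yl]triphenylphosphonium trifluoromethanesulfonate
Conditions: PPh3 (1.1 equiv), TMSOTf (1.1 equiv), CH2Cl2, −78 to 0 °C
Reagents that add atoms: triphenylphosphine, c1ccc(cc1)P(c1ccccc1)c1ccccc1; trimethylsilyl trifluoromethanesulfonate, C[Si](C)(C)OS(=O)(=O)C(F)(F)F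
Why: TMSOTf ionises the acetal to a propargylic oxocarbenium ion that PPh3 traps at carbon, the known conversion of acetals into α-alkoxyphosphonium salts.

Step 3
Reactants: 4 the phosphonium triflate; 5 (tert-butyldimethylsilyloxy)acetaldehyde
Product: 7 tert-butyl{[(6E)-3-ethoxyocta-2,6-dien-4-yn-1-yl]oxy}dimethylsilane (2E/2Z mixture), via phosphorus ylide 6 (not isolated)
Conditions: NaN(SiMe3)2 (1.05 equiv), THF, −78 °C; then 5, −78 °C to rt
Reagents that add atoms: none
Why: Wittig olefination of the α-ethoxy ylide with the aldehyde should give the trisubstituted enol ether, whose E/Z ratio is immaterial because this double bond is consumed in step 8.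

Step 4
Reactants: 8 orsellinic acid (2,4-dihydroxy-6-methylbenzoic acid); 9 tert-butyl 2-bromopropanoate (racemic)
Product: 10 1-tert-butoxy-1-oxopropan-2-yl 2,4-dihydroxy-6-methylbenzoate
Conditions: KHCO3 (1.1 equiv), DMF, rt to 40 °C
Reagents that add atoms: none
Why: bicarbonate deprotonates only the carboxylic acid, and SN2 alkylation of the carboxylate avoids attack at the hindered aroyl carbon, so the hindered ester is made at the easy secondary position.

Step 5
Reactants: 10 the dihydroxy ester
Product: 11 1-tert-butoxy-1-oxopropan-2-yl 4-(tert-butyldimethylsilyloxy)-2-hydroxy-6-methylbenzoate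
Conditions: TBSCl (1.05 equiv), imidazole, CH2Cl2, 0 °C
Reagents that add atoms: tert-butyldimethylsilyl chloride, CC(C)(C)[Si](C)(C)Cl
Why: the para hydroxyl lacks the hydrogen bond to the ester carbonyl that deactivates the ortho hydroxyl, so one equivalent of silyl chloride should silylate it selectively.

Step 6
Reactants: 11 the mono-silyl ether
Product: 12 1-tert-butoxy-1-oxopropan-2-yl 4-(tert-butyldimethylsilyloxy)-2-methoxy-6-methylbenzoate
Conditions: MeOH, PPh3, DIAD, THF, 0 °C to rt
Reagents that add atoms: methanol, CO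
Why: Mitsunobu etherification methylates the remaining hydrogen-bonded phenol under neutral conditions that leave the aryl silyl ether and both esters intact.

Step 7
Reactants: 12 the tert-butyl ester
Product: 13 2-{[4-(tert-butyldimethylsilyloxy)-2-methoxy-6-methylbenzoyl]oxy}propanoic acid
Conditions: TFA, CH2Cl2, 0 °C to rt
Reagents that add atoms: none
Why: acidolysis of the tert-butyl ester (E1) frees the acid, while aryl silyl ethers and the hindered benzoate tolerate brief exposure to TFA.

Step 8
Reactants: 13 the acid; 7 the enol ether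
Product: 16 3-[(tert-butyldimethylsilyloxy)methyl]-2-ethoxy-1-methyl-4-oxo-2-[(3E)-pent-3-en-1-yn-1-yl]cyclobutyl 4-(tert-butyldimethylsilyloxy)-2-methoxy-6-methylbenzoate (racemic diastereomer mixture), via acid chloride 14 (not isolated), via aroyloxy(methyl)ketene 15 (not isolated)
Conditions: (COCl)2, DMF (cat.), CH2Cl2, 0 °C to rt, evaporate; then slow addition to 7 and Et3N, toluene, 90 °C
Reagents that add atoms: none
Why: dehydrohalogenation gives the methyl(aroyloxy)ketene, whose carbonyl carbon is attacked by the nucleophilic β-carbon of the enol ether in a thermal ketene–enol ether [2+2] cycloaddition with 3-alkoxycyclobutanone regiochemistry (C8–C8a and C7–C4a bonds); the stereocentres formed here are not carried into the product.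

Step 9
Reactants: 16 the cyclobutanone; 17 tert-butyldimethyl(vinyloxy)silane
Product: 18 6-(tert-butyldimethylsilyloxy)-4-ethoxy-1-methyl-2-oxo-4-[(3E)-pent-3-en-1-yn-1-yl]-3-[(tert-butyldimethylsilyloxy)methyl]cyclohexyl 4-(tert-butyldimethylsilyloxy)-2-methoxy-6-methylbenzoate (racemic; ring silyloxy group trans to the aroyloxy group; mixture at the ethoxy- and silyloxymethyl-bearing carbons)
Conditions: EtAlCl2 (1.5 equiv), 17 (3 equiv), CH2Cl2, −78 to −45 °C; aq. NaHCO3
Reagents that add atoms: none
Why: EtAlCl2 binds the cyclobutanone oxygen and heterolyses the more substituted C7–C4a bond to a zwitterion (aluminium enolate at C8/C7, propargylic oxocarbenium ion at C4a); the vinyl silyl ether attacks C4a through its CH2 terminus (C4a–C5 bond) and the resulting silyloxocarbenium ion at C6 is captured by enolate carbon C7 (C6–C7 bond). The closest known reaction type is the Lewis acid-promoted formal [4+2] cycloaddition of 3-alkoxycyclobutanones with silyl enol ethers. Ring B closes by a 6-(enolendo)-exo-trig Mukaiyama-type aldol addition. C6 and C7 are set relative to each other in a chair-like transition state in which the chelated (Z)-enolate places the aroyloxy group and the C6 silyloxy group equatorial and the methyl group axial, which should give the trans C6–O/C7–O relationship of the target; no absolute control is exerted, so 18 is racemic. The step needs cleavage of C7–C4a rather than C8a–C4a, secured by the anion-stabilising acyloxy group and the higher substitution at C7, and attack at the oxocarbenium carbon rather than at the alkyne terminus, secured by oxygen stabilisation of the charge at C4a.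

Step 10
Reactants: 18 the cyclohexanone
Product: 21 rac-(6R*,7S*)-6-(tert-butyldimethylsilyloxy)-7-methyl-8-oxo-3-[(E)-prop-1-enyl]-5,6,7,8-tetrahydro-1H-isochromen-7-yl 4-(tert-butyldimethylsilyloxy)-2-methoxy-6-methylbenzoate, via enynone 19 (not isolated), via enynol 20 (not isolated)
Conditions: CSA (0.2 equiv), MeOH/CH2Cl2 (1:4), 0 °C to rt
Reagents that add atoms: none
Why: acid should promote, through the enol of the C8 ketone, β-elimination of ethanol from the tertiary propargylic carbon C4a, methanolysis of the primary silyl ether and 6-endo-dig oxa-Michael addition of the C1 hydroxyl to the δ-carbon C3 of the enynone, while the hindered secondary and the aryl silyl ethers survive.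

Step 11
Reactants: 21 the bis-silyl ether
Product: 22 rac-(6R*,7S*)-6-hydroxy-7-methyl-8-oxo-3-[(E)-prop-1-enyl]-5,6,7,8-tetrahydro-1H-isochromen-7-yl 4-hydroxy-2-methoxy-6-methylbenzoate
Conditions: HF·pyridine, pyridine, THF, 0 °C to rt
Reagents that add atoms: none
Why: fluoride-mediated desilylation under buffered, weakly acidic conditions removes both silyl ethers without the alkoxide formation that could open the β-hydroxy ketone by retro-aldol reaction.

Step 12
Reactants: 22 the racemate
Product: 23 (6R,7S)-6-hydroxy-7-methyl-8-oxo-3-[(E)-prop-1-enyl]-5,6,7,8-tetrahydro-1H-isochromen-7-yl 4-hydroxy-2-methoxy-6-methylbenzoate (target)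
Conditions: preparative chiral SFC, amylose tris(3,5-dimethylphenylcarbamate) phase, CO2/MeOH
Reagents that add atoms: none
Why: resolution on a chiral stationary phase separates the enantiomers without any bond change, so the trans configuration from step 9 is carried into the (6R,7S) enantiomer, whose assignment would be checked by chiroptical comparison or crystallography.

Compound list
1 | (E)-1-bromoprop-1-ene | C/C=C/Br | starting material
2 | 3,3-diethoxyprop-1-yne | C#CC(OCC)OCC | starting material
3 | (2E)-6,6-diethoxyhex-2-en-4-yne | C/C=C/C#CC(OCC)OCC | intermediate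
4 | [(4E)-1-ethoxyhex-4-en-2-yn-1-yl]triphenylphosphonium trifluoromethanesulfonate | C/C=C/C#CC(OCC)[P+](c1ccccc1)(c1ccccc1)c1ccccc1.[O-]S(=O)(=O)C(F)(F)F | intermediate
5 | (tert-butyldimethylsilyloxy)acetaldehyde | O=CCO[Si](C)(C)C(C)(C)C | starting material
6 | [(4E)-1-ethoxyhex-4-en-2-yn-1-ylidene]triphenylphosphorane | C/C=C/C#CC(OCC)=P(c1ccccc1)(c1ccccc1)c1ccccc1 | intermediate
7 | tert-butyl{[(6E)-3-ethoxyocta-2,6-dien-4-yn-1-yl]oxy}dimethylsilane (2E/2Z mixture) | C/C=C/C#CC(OCC)=CCO[Si](C)(C)C(C)(C)C | intermediate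
8 | orsellinic acid | Cc1cc(O)cc(O)c1C(=O)O | starting material
9 | tert-butyl 2-bromopropanoate (racemic) | CC(Br)C(=O)OC(C)(C)C | starting material
10 | 1-tert-butoxy-1-oxopropan-2-yl 2,4-dihydroxy-6-methylbenzoate | Cc1cc(O)cc(O)c1C(=O)OC(C)C(=O)OC(C)(C)C | intermediate
11 | 1-tert-butoxy-1-oxopropan-2-yl 4-(tert-butyldimethylsilyloxy)-2-hydroxy-6-methylbenzoate | Cc1cc(O[Si](C)(C)C(C)(C)C)cc(O)c1C(=O)OC(C)C(=O)OC(C)(C)C | intermediate
12 | 1-tert-butoxy-1-oxopropan-2-yl 4-(tert-butyldimethylsilyloxy)-2-methoxy-6-methylbenzoate | Cc1cc(O[Si](C)(C)C(C)(C)C)cc(OC)c1C(=O)OC(C)C(=O)OC(C)(C)C | intermediate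
13 | 2-{[4-(tert-butyldimethylsilyloxy)-2-methoxy-6-methylbenzoyl]oxy}propanoic acid | Cc1cc(O[Si](C)(C)C(C)(C)C)cc(OC)c1C(=O)OC(C)C(=O)O | intermediate
14 | 2-{[4-(tert-butyldimethylsilyloxy)-2-methoxy-6-methylbenzoyl]oxy}propanoyl chloride | Cc1cc(O[Si](C)(C)C(C)(C)C)cc(OC)c1C(=O)OC(C)C(=O)Cl | intermediate
15 | 1-oxoprop-1-en-2-yl 4-(tert-butyldimethylsilyloxy)-2-methoxy-6-methylbenzoate (ketene) | Cc1cc(O[Si](C)(C)C(C)(C)C)cc(OC)c1C(=O)OC(C)=C=O | intermediate
16 | 3-[(tert-butyldimethylsilyloxy)methyl]-2-ethoxy-1-methyl-4-oxo-2-[(3E)-pent-3-en-1-yn-1-yl]cyclobutyl 4-(tert-butyldimethylsilyloxy)-2-methoxy-6-methylbenzoate (racemic diastereomer mixture) | C/C=C/C#CC1(OCC)C(CO[Si](C)(C)C(C)(C)C)C(=O)C1(C)OC(=O)c2c(C)cc(O[Si](C)(C)C(C)(C)C)cc2OC | intermediate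
17 | tert-butyldimethyl(vinyloxy)silane | C=CO[Si](C)(C)C(C)(C)C | starting material
18 | 6-(tert-butyldimethylsilyloxy)-4-ethoxy-1-methyl-2-oxo-4-[(3E)-pent-3-en-1-yn-1-yl]-3-[(tert-butyldimethylsilyloxy)methyl]cyclohexyl 4-(tert-butyldimethylsilyloxy)-2-methoxy-6-methylbenzoate (racemic, silyloxy trans to aroyloxy) | C/C=C/C#CC1(OCC)C[C@@H](O[Si](C)(C)C(C)(C)C)[C@](C)(OC(=O)c2c(C)cc(O[Si](C)(C)C(C)(C)C)cc2OC)C(=O)C1CO[Si](C)(C)C(C)(C)C | intermediate
19 | 6-(tert-butyldimethylsilyloxy)-1-methyl-2-oxo-4-[(3E)-pent-3-en-1-yn-1-yl]-3-[(tert-butyldimethylsilyloxy)methyl]cyclohex-3-en-1-yl 4-(tert-butyldimethylsilyloxy)-2-methoxy-6-methylbenzoate (racemic enynone) | C/C=C/C#CC1=C(CO[Si](C)(C)C(C)(C)C)C(=O)[C@@](C)(OC(=O)c2c(C)cc(O[Si](C)(C)C(C)(C)C)cc2OC)[C@H](O[Si](C)(C)C(C)(C)C)C1 | intermediate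
20 | 6-(tert-butyldimethylsilyloxy)-3-(hydroxymethyl)-1-methyl-2-oxo-4-[(3E)-pent-3-en-1-yn-1-yl]cyclohex-3-en-1-yl 4-(tert-butyldimethylsilyloxy)-2-methoxy-6-methylbenzoate (racemic enynol) | C/C=C/C#CC1=C(CO)C(=O)[C@@](C)(OC(=O)c2c(C)cc(O[Si](C)(C)C(C)(C)C)cc2OC)[C@H](O[Si](C)(C)C(C)(C)C)C1 | intermediate
21 | rac-(6R*,7S*)-6-(tert-butyldimethylsilyloxy)-7-methyl-8-oxo-3-[(E)-prop-1-enyl]-5,6,7,8-tetrahydro-1H-isochromen-7-yl 4-(tert-butyldimethylsilyloxy)-2-methoxy-6-methylbenzoate | C/C=C/C1=CC2=C(CO1)C(=O)[C@@](C)(OC(=O)c1c(C)cc(O[Si](C)(C)C(C)(C)C)cc1OC)[C@H](O[Si](C)(C)C(C)(C)C)C2 | intermediate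
22 | rac-(6R*,7S*)-6-hydroxy-7-methyl-8-oxo-3-[(E)-prop-1-enyl]-5,6,7,8-tetrahydro-1H-isochromen-7-yl 4-hydroxy-2-methoxy-6-methylbenzoate | C/C=C/C1=CC2=C(CO1)C(=O)[C@@](C)(OC(=O)c1c(C)cc(O)cc1OC)[C@H](O)C2.C/C=C/C1=CC2=C(CO1)C(=O)[C@](C)(OC(=O)c1c(C)cc(O)cc1OC)[C@@H](O)C2 | intermediate
23 | (6R,7S)-6-hydroxy-7-methyl-8-oxo-3-[(E)-prop-1-enyl]-5,6,7,8-tetrahydro-1H-isochromen-7-yl 4-hydroxy-2-methoxy-6-methylbenzoate | C/C=C/C1=CC2=C(CO1)C(=O)[C@@](C)(OC(=O)c1c(C)cc(O)cc1OC)[C@H](O)C2 | target

Total step count: 12. Longest linear sequence: 9 steps (steps 4–12, from orsellinic acid).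

Steps most likely to fail

Step 9. The aldol ring closure may pass through the other enolate geometry or a boat-like arrangement and give poor trans/cis selectivity at C6. The fallback sets out from 16 and comes back at 18, and it sets C6 by substrate-controlled reduction instead of by the aldol closure. The cycloaddition is run with trimethyl(vinyloxy)silane, which should give the trimethylsilyl ether F1. Acidic work-up hydrolyses it to the free C6 carbinol F2 as an epimer mixture. Dess–Martin periodinane (NaHCO3 buffer) oxidises this to the 1,3-diketone F3. Chelation-controlled reduction with Zn(BH4)2 in Et2O at −20 °C should deliver hydride anti to the axial C7 methyl group at the more accessible C6 carbonyl and give the trans carbinol F4. TBSOTf/2,6-lutidine then returns to 18.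

Step 8. The aroyloxy(methyl)ketene may dimerise faster than it closes the congested four-membered ring, in which two fully substituted carbons (C7 and C4a) are joined. The fallback sets out from 13 and comes back at 16, and it replaces the ketene by a more electrophilic keteniminium ion. Acid chloride 14 is converted with dimethylamine into the N,N-dimethylamide F5. Tf2O and 2,6-di-tert-butyl-4-methylpyridine in CH2Cl2 generate the keteniminium salt, which should undergo [2+2] cycloaddition with 7 to the cyclobutaniminium triflate F6. Hydrolysis with aqueous NaHCO3 returns to 16.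

Step 10. Under Brønsted acid the elimination at C4a may stall, the C1 hydroxyl may close 5-exo onto C4 instead of 6-endo onto C3, or the C6 silyl ether may be lost. The fallback sets out from 18 and comes back at 21, and it separates the three events and hands the ring closure to a soft π-acid. BF3·OEt2 in CH2Cl2 at −20 °C effects loss of ethanol to give isolated enynone 19. HF·pyridine buffered with pyridine at 0 °C removes only the primary silyl ether to give isolated enynol 20. Cationic monovalent gold [AuCl(PPh3)/AgOTf, CH2Cl2, rt] then catalyses the 6-endo-dig hydroalkoxylation to 21. This fallback makes no compound outside the list (F0).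

Further compounds
F1 | step 9 | 4-ethoxy-1-methyl-2-oxo-4-[(3E)-pent-3-en-1-yn-1-yl]-3-[(tert-butyldimethylsilyloxy)methyl]-6-(trimethylsilyloxy)cyclohexyl 4-(tert-butyldimethylsilyloxy)-2-methoxy-6-methylbenzoate (racemic, epimer mixture) | C/C=C/C#CC1(OCC)CC(O[Si](C)(C)C)C(C)(OC(=O)c2c(C)cc(O[Si](C)(C)C(C)(C)C)cc2OC)C(=O)C1CO[Si](C)(C)C(C)(C)C
F2 | step 9 | 4-ethoxy-6-hydroxy-1-methyl-2-oxo-4-[(3E)-pent-3-en-1-yn-1-yl]-3-[(tert-butyldimethylsilyloxy)methyl]cyclohexyl 4-(tert-butyldimethylsilyloxy)-2-methoxy-6-methylbenzoate (racemic, epimer mixture) | C/C=C/C#CC1(OCC)CC(O)C(C)(OC(=O)c2c(C)cc(O[Si](C)(C)C(C)(C)C)cc2OC)C(=O)C1CO[Si](C)(C)C(C)(C)C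
F3 | step 9 | 4-ethoxy-1-methyl-2,6-dioxo-4-[(3E)-pent-3-en-1-yn-1-yl]-3-[(tert-butyldimethylsilyloxy)methyl]cyclohexyl 4-(tert-butyldimethylsilyloxy)-2-methoxy-6-methylbenzoate (racemic) | C/C=C/C#CC1(OCC)CC(=O)C(C)(OC(=O)c2c(C)cc(O[Si](C)(C)C(C)(C)C)cc2OC)C(=O)C1CO[Si](C)(C)C(C)(C)C
F4 | step 9 | 4-ethoxy-6-hydroxy-1-methyl-2-oxo-4-[(3E)-pent-3-en-1-yn-1-yl]-3-[(tert-butyldimethylsilyloxy)methyl]cyclohexyl 4-(tert-butyldimethylsilyloxy)-2-methoxy-6-methylbenzoate (racemic, hydroxyl trans to aroyloxy) | C/C=C/C#CC1(OCC)C[C@@H](O)[C@](C)(OC(=O)c2c(C)cc(O[Si](C)(C)C(C)(C)C)cc2OC)C(=O)C1CO[Si](C)(C)C(C)(C)C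
F5 | step 8 | 1-(dimethylamino)-1-oxopropan-2-yl 4-(tert-butyldimethylsilyloxy)-2-methoxy-6-methylbenzoate | Cc1cc(O[Si](C)(C)C(C)(C)C)cc(OC)c1C(=O)OC(C)C(=O)N(C)C
F6 | step 8 | N-{2-[4-(tert-butyldimethylsilyloxy)-2-methoxy-6-methylbenzoyloxy]-3-ethoxy-2-methyl-3-[(3E)-pent-3-en-1-yn-1-yl]-4-[(tert-butyldimethylsilyloxy)methyl]cyclobutylidene}-N-methylmethanaminium trifluoromethanesulfonate | C/C=C/C#CC1(OCC)C(CO[Si](C)(C)C(C)(C)C)C(=[N+](C)C)C1(C)OC(=O)c2c(C)cc(O[Si](C)(C)C(C)(C)C)cc2OC.[O-]S(=O)(=O)C(F)(F)F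
F0 | step 10 | none | none
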